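I want to know what this flask holds at 15 d, and whether it has stopped.

| setting | green | amber | red | flask |
|---|---|---|---|---|
| starting material | 0.14 M | 0.56 M | 0.28 M | 0.28 M |
| protic impurity | 0.056 M | 0.056 M | 0.11 M | 0.0560 M |
| remark | run made earlier | run made earlier | run made earlier |  |
| time |  |  |  | 15 d |

- green (time / d: target / %, isomer of the product B / %): 1.25: 17, 14; 4.00: 12, 15; 8.00: 15, 16; 10.0: 16, 17; 15.0: 13, 16
- amber (time / d: target / %, isomer of the product B / %): 1.25: 21, 22; 4.00: 19, 25; 8.00: 20, 27; 10.0: 19, 26; 15.0: 20, 25
- red (time / d: target / %, isomer of the product B / %): 3.00: 14, 15; 6.00: 11, 17; 10.0: 14, 20; 12.0: 14, 17; 15.0: 14, 17

(standard deviation of a reading: 1.5 percentage points)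

- why nothing more happens at 15 d, or that something still does (all of the starting material has reacted / it is still moving / forward and back rates have come level)
- target at 15 d, in percent of the starting material charged
- isomer of the product B at 15 d, in percent of the starting material charged
- isomer of the product A at 15 d, in percent of the starting material charged

- the earlier runs were read with a standard deviation of 1.5 percentage points
- the reaction counts as stopped when no species that holds the starting material changes by six tenths of a point or more over the second half of the time

I reckon with the free fraction, the part of the charge left if every protic impurity takes one starting material for good, as limiting reagent of that loss: here 0.800. Does it order the earlier runs? Their readings wander about a level, so I replace each curve by its mean and divide target plus isomer of the product B by the run's free fraction. Green, with 0.600, gives 0.503. Amber, with 0.900, gives 0.498. Red, with 0.607, gives 0.504.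

A steady share looks to me like isomers whose forward and back rates have come level, thermodynamic control, so I carry 0.502. On this reckoning I expect this flask to hold 40.1% of target plus isomer of the product B. Amber's means, 19.8% to 25.0%, split that into 17.7% target and 22.4% isomer of the product B. The remaining 39.9% is shared by isomer of the product A and starting material, so I put isomer of the product A below it.

The forecast gives 16.8% target, 20.3% isomer of the product B and 62.9% isomer of the product A, and for the end: all of the starting material has reacted. Its ground for the last number: “I assume A is the unmeasured balance, since it was never read.” Here I differ, since its figure is larger than my remainder.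

The flask gives 17.5% target, 22.7% isomer of the product B and 20.8% isomer of the product A, and for the end: forward and back rates have come level.

    starting material ⇌ target (K = 0.948, k = 4.67 × 10⁻⁵ s⁻¹)
    target ⇌ isomer of the product A (K = 1.19, k = 8.85 × 10⁻⁵ s⁻¹)
    isomer of the product A ⇌ starting material (k = 1.53 × 10⁻⁵ s⁻¹)
    starting material + protic impurity → quenched substrate (k = 9.84 × 10⁻⁴ M⁻¹ s⁻¹)
    starting material → decomposition product (k = 2.37 × 10⁻⁸ s⁻¹)
    target ⇌ isomer of the product B (K = 1.30, k = 1.27 × 10⁻⁵ s⁻¹)

In this flask at 15 d, quenched substrate stands at 20.0%, the part of the charge outside the free fraction 0.800, and starting material is still there at 18.4%. By their step alone, both ways together, isomer of the product A and starting material relax with a half-life of 0.246 d, short against 15 d.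

The neighbour charged with 0.14 M of protic impurity has a free fraction of 0.500, so the share 0.502 gives 25.1% of target plus isomer of the product B. Computed, that neighbour holds 10.9% target and 14.2% isomer of the product B.

The readings are simulated for substances that don't exist; the scatter is artificial.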